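**Retrosynthetic overview**

- The strategy rests on ring B (C5–C10). It is a 2-methylcyclohex-2-enone whose C5 carries the gem-dimethyl carbon C4 and whose neighbour C10 is a methyl-bearing quaternary carbon. With the carbonyl moved from C7 back to C9, this ring is (R)-carvone: the isopropenyl carbon is C4 and carvone C6 is C10.
- The 6β-acetoxy-8-en-7-one is unfolded to a 9-hydroxy-7-en-6-one (Luche reduction, acetylation, oxidative 1,3-transposition). That comes from the 6,8-diene by singlet-oxygen [4+2] addition and Kornblum–DeLaMare opening.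
- The C9–C11 bond is cut by a Negishi coupling of the C9 dienyl triflate with a C11–C16 alkylzinc that carries C13 and is cut out of (R)-linalool.
- Ring B is present from the start. Ring A is closed second, at C3–C4, by hydrogen-atom-transfer radical cyclization of the isopropenyl group onto an acrylate arm on C10. The extra ester on C2 is then removed by Barton decarboxylation.
- C10 is built by two kinetic enolate alkylations of carvone: iodomethane, then methyl 2-(bromomethyl)acrylate anti to the isopropenyl group.

Key step: step 3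

Remark on the chemistry: the side chain has only two CH2 groups (C11, C12) between C9 and C13, so the organozinc must be the six-carbon unit C11–C16. (R)-Linalool is therefore cleaved at C6=C7 and then loses C6 by iododecarboxylation. Epimer mixtures at carvone C6 in 3 and at C2 in 7–9 are carried on, because these centres are planarized or lose their substituent.

**Route**

Step 1
Reactants: 1 (R)-carvone
Product: 3 (5R)-2,6-dimethyl-5-(prop-1-en-2-yl)cyclohex-2-en-1-one (6-methylcarvone as a C6 epimer mixture), via carvone lithium enolate 2 (not isolated)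
Conditions: LiN(i-Pr)2 (LDA), THF, −78 °C; MeI, −78 to 0 °C
Reagents that add atoms: iodomethane CI
Why: Kinetic deprotonation occurs at the α' CH2 (carvone C6) and the cross-conjugated enolate is methylated in an SN2 enolate alkylation; the configuration of the new centre does not matter because it is enolized again in step 2.

Step 2
Reactants: 3 6-methylcarvone; 4 methyl 2-(bromomethyl)acrylate
Product: 6 methyl 2-{[(1S,6S)-1,3-dimethyl-2-oxo-6-(prop-1-en-2-yl)cyclohex-3-en-1-yl]methyl}prop-2-enoate (acrylate arm trans to isopropenyl), via 6-methylcarvone lithium enolate 5 (not isolated)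
Conditions: LiN(i-Pr)2 (LDA), THF, −78 °C; 4, −78 to −20 °C
Reagents that add atoms: none
Why: Enolate alkylation with the activated allylic bromide (SN2 or SN2' addition–elimination, same product) should take place on the enolate face anti to the neighbouring isopropenyl group, which sets the quaternary centre (future C10) with the acrylate arm trans to the future C4.

Step 3
Reactants: 6 methyl 2-{[(1S,6S)-1,3-dimethyl-2-oxo-6-(prop-1-en-2-yl)cyclohex-3-en-1-yl]methyl}prop-2-enoate
Product: 7 methyl (4aS,8aS)-4,4,7,8a-tetramethyl-8-oxo-1,2,3,4,4a,5,8,8a-octahydronaphthalene-2-carboxylate (trans-fused; C2 epimer mixture)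
Conditions: Fe(acac)3 (30 mol %), PhSiH3 (2.5 equiv), EtOH/ethylene glycol 5:1, 0.02 M, argon, 60 °C
Reagents that add atoms: none
Why: Fe(acac)3 and PhSiH3 in ethanol generate an iron hydride that delivers a hydrogen atom to the CH2 terminus of the electron-rich isopropenyl group, so the tertiary C4 radical forms with its second methyl in place; this nucleophilic radical adds to the unsubstituted acrylate carbon C3, and the α-ester radical is reduced by divalent iron and protonated by the solvent. The closest known reaction type is the iron-mediated hydrogen-atom-transfer reductive olefin–acrylate coupling (Giese type), used here intramolecularly. Ring A closes in the 6-endo-trig mode (C4 to C3), the 5-exo alternative at the ester-bearing C2 being mismatched in polarity and hindered. No stereocentre of the target is created: C2 forms as an epimer mixture that is deleted in step 5, and the ring fusion can only be trans because the C4 radical on C5 and the acrylate arm on C10 were placed anti in step 2 and join through a chair-like transition state with both new ring bonds equatorial on ring B. The step needs hydrogen-atom transfer to the isopropenyl group in preference to the acrylate and the ring B enone, which the higher reactivity of the electron-rich 1,1-disubstituted alkene towards the metal hydride and high dilution should secure.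

Step 4
Reactants: 7 methyl (4aS,8aS)-4,4,7,8a-tetramethyl-8-oxo-1,2,3,4,4a,5,8,8a-octahydronaphthalene-2-carboxylate
Product: 8 (4aS,8aS)-4,4,7,8a-tetramethyl-8-oxo-1,2,3,4,4a,5,8,8a-octahydronaphthalene-2-carboxylic acid (C2 epimer mixture)
Conditions: LiOH·H2O, THF/MeOH/H2O, rt; aq. HCl work-up
Reagents that add atoms: lithium hydroxide [Li+].[OH-]
Why: Saponification of an unhindered secondary methyl ester; the enone has no α' hydrogens and the ring fusion centres are not epimerizable.

Step 5
Reactants: 8 (4aS,8aS)-4,4,7,8a-tetramethyl-8-oxo-1,2,3,4,4a,5,8,8a-octahydronaphthalene-2-carboxylic acid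
Product: 10 (4aS,8aS)-2,5,5,8a-tetramethyl-4a,5,6,7,8,8a-hexahydronaphthalen-1(4H)-one, via Barton ester 9 (not isolated)
Conditions: N-hydroxypyridine-2-thione, DCC, DMAP (cat.), CH2Cl2, dark, rt; then t-BuSH, hν (tungsten lamp), PhH, rt
Reagents that add atoms: none
Why: Barton reductive decarboxylation: the thiohydroxamate ester fragments to the secondary C2 radical, which takes a hydrogen atom from the thiol and has no cyclization path to the distant enone.

Step 6
Reactants: 10 (4aS,8aS)-2,5,5,8a-tetramethyl-4a,5,6,7,8,8a-hexahydronaphthalen-1(4H)-one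
Product: 12 (4aS,8aS)-2,5,5,8a-tetramethyl-4a,5,6,7,8,8a-hexahydronaphthalen-1-yl trifluoromethanesulfonate (C9 triflate of the 6,8-diene), via lithium dienolate 11 (not isolated)
Conditions: LiN(i-Pr)2 (LDA), THF, −78 to −20 °C; PhNTf2, −78 °C to rt
Reagents that add atoms: N-phenylbis(trifluoromethanesulfonimide) O=S(=O)(N(c1ccccc1)S(=O)(=O)C(F)(F)F)C(F)(F)F
Why: C10 is quaternary, so the base can only remove a γ-hydrogen at C6 to give the linear dienolate, and O-sulfonylation gives the dienyl triflate (enol triflate formation); C5 is not touched.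

Step 7
Reactants: 13 (R)-linalool
Product: 14 (R)-triethyl[(3,7-dimethylocta-1,6-dien-3-yl)oxy]silane
Conditions: Et3SiOTf, 2,6-lutidine, CH2Cl2, −78 to 0 °C
Reagents that add atoms: triethylsilyl trifluoromethanesulfonate CC[Si](CC)(CC)OS(=O)(=O)C(F)(F)F
Why: Silyl triflate silylation of a tertiary alcohol; the ether masks the linalool-type tertiary allylic alcohol, which would otherwise undergo the chromium transposition of step 15.

Step 8
Reactants: 14 (R)-triethyl[(3,7-dimethylocta-1,6-dien-3-yl)oxy]silane
Product: 15 (R)-4-methyl-4-(triethylsilyloxy)hex-5-enal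
Conditions: O3, CH2Cl2/MeOH, NaHCO3, −78 °C, Sudan Red 7B end point; Me2S, −78 °C to rt
Reagents that add atoms: ozone [O-][O+]=O
Why: Ozonolysis with an indicator dye should cleave the electron-rich trisubstituted alkene well before the hindered vinyl group next to the silyloxy carbon.

Step 9
Reactants: 15 (R)-4-methyl-4-(triethylsilyloxy)hex-5-enal
Product: 16 (R)-4-methyl-4-(triethylsilyloxy)hex-5-enoic acid
Conditions: NaClO2, NaH2PO4, 2-methylbut-2-ene, t-BuOH/H2O, 0 °C to rt
Reagents that add atoms: sodium chlorite [Na+].[O-]Cl=O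
Why: Pinnick oxidation converts the aldehyde to the acid under buffered conditions that leave the vinyl group and the tertiary silyl ether alone.

Step 10
Reactants: 16 (R)-4-methyl-4-(triethylsilyloxy)hex-5-enoic acid
Product: 18 (R)-triethyl[(5-iodo-3-methylpent-1-en-3-yl)oxy]silane, via Barton ester 17 (not isolated)
Conditions: N-hydroxypyridine-2-thione, DCC, DMAP (cat.), CH2Cl2, dark, 0 °C to rt; then CHI3, hν (tungsten lamp), PhH, rt
Reagents that add atoms: iodoform IC(I)I
Why: Barton decarboxylative iodination: the primary radical left after loss of CO2 abstracts iodine from iodoform, which removes linalool C6 and leaves the C11 iodide; the radical has no fast cyclization onto the vinyl group.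

Step 11
Reactants: 12 (4aS,8aS)-2,5,5,8a-tetramethyl-4a,5,6,7,8,8a-hexahydronaphthalen-1-yl trifluoromethanesulfonate; 18 (R)-triethyl[(5-iodo-3-methylpent-1-en-3-yl)oxy]silane
Product: 20 triethyl{[(13R)-labda-6,8,14-trien-13-yl]oxy}silane (5α-H and 10β-CH3), via alkylzinc iodide 19 (not isolated)
Conditions: 18, Zn dust (activated by BrCH2CH2Br and Me3SiCl), LiCl, THF, 35 °C; then 12, Pd(dppf)Cl2 (5 mol %), THF/NMP, 60 °C
Reagents that add atoms: none
Why: Negishi coupling of a primary alkylzinc halide with an alkenyl triflate forms C9–C11; the wide-bite-angle diphosphine should favour reductive elimination over β-hydride elimination, and the silyloxy group is too remote from zinc to eliminate.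

Step 12
Reactants: 20 triethyl{[(13R)-labda-6,8,14-trien-13-yl]oxy}silane
Product: 22 (13R)-9α-hydroxy-13-(triethylsilyloxy)labda-7,14-dien-6-one, via 6α,9α-endoperoxide 21 (not isolated)
Conditions: O2, tetraphenylporphyrin (cat.), visible light, CH2Cl2, −20 °C; then Et3N, 0 °C to rt
Reagents that add atoms: dioxygen O=O
Why: Singlet oxygen adds [4+2] to the cisoid ring B diene from the α face opposite the C10 methyl, and Kornblum–DeLaMare fragmentation removes the only peroxide α-hydrogen (C6–H) to give the C6 ketone and the C9 tertiary alcohol; the C9 configuration is erased in step 15.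

Step 13
Reactants: 22 (13R)-9α-hydroxy-13-(triethylsilyloxy)labda-7,14-dien-6-one
Product: 23 (13R)-13-(triethylsilyloxy)labda-7,14-diene-6β,9α-diol
Conditions: NaBH4, CeCl3·7H2O, MeOH, −40 to 0 °C
Reagents that add atoms: none
Why: Luche 1,2-reduction of the enone; hydride should reach C6 from the α face because the β face is screened by the axial C10 methyl and the 4β methyl, which gives the axial 6β alcohol required by the target.

Step 14
Reactants: 23 (13R)-13-(triethylsilyloxy)labda-7,14-diene-6β,9α-diol
Product: 24 (13R)-9α-hydroxy-13-(triethylsilyloxy)labda-7,14-dien-6β-yl acetate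
Conditions: Ac2O, DMAP, Et3N, CH2Cl2, rt to 40 °C
Reagents that add atoms: acetic anhydride CC(=O)OC(C)=O
Why: DMAP-catalysed acylation takes the secondary allylic 6β alcohol and leaves the tertiary C9 alcohol free.

Step 15
Reactants: 24 (13R)-9α-hydroxy-13-(triethylsilyloxy)labda-7,14-dien-6β-yl acetate
Product: 25 (13R)-7-oxo-13-(triethylsilyloxy)labda-8,14-dien-6β-yl acetate
Conditions: pyridinium chlorochromate C5H5NH[CrO3Cl], NaOAc, 4 Å molecular sieves, CH2Cl2, rt
Reagents that add atoms: pyridinium chlorochromate [O-][Cr](=O)(=O)Cl.c1cc[nH+]cc1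
Why: Babler–Dauben oxidative transposition: the C9 chromate ester shifts [3,3] to C7 and is oxidized there, which gives the tetrasubstituted 8-en-7-one; the buffer protects the silyl ether and the C6 acetate centre is not involved.

Step 16
Reactants: 25 (13R)-7-oxo-13-(triethylsilyloxy)labda-8,14-dien-6β-yl acetate
Product: 26 (13R)-13-hydroxy-7-oxolabda-8,14-dien-6β-yl acetate (CNP0328351.1)
Conditions: HF·pyridine, pyridine, THF, 0 °C to rt
Reagents that add atoms: none
Why: Buffered fluoride cleavage of the triethylsilyl ether is non-basic, so the α-acetoxy ketone should neither epimerize at C6 nor lose its acetate, and the tertiary allylic alcohol is not ionized.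

**Compound list**

1 | (R)-carvone | CC1=CC[C@H](CC1=O)C(C)=C | starting material
2 | carvone lithium enolate | CC1=CC[C@H](C=C1O[Li])C(C)=C | intermediate (not isolated)
3 | (5R)-2,6-dimethyl-5-(prop-1-en-2-yl)cyclohex-2-en-1-one, C6 epimer mixture | CC1=CC[C@H](C(C)C1=O)C(C)=C | intermediate
4 | methyl 2-(bromomethyl)acrylate | COC(=O)C(=C)CBr | starting material
5 | 6-methylcarvone lithium enolate | CC1=CC[C@H](C(C)=C1O[Li])C(C)=C | intermediate (not isolated)
6 | methyl 2-{[(1S,6S)-1,3-dimethyl-2-oxo-6-(prop-1-en-2-yl)cyclohex-3-en-1-yl]methyl}prop-2-enoate | O=C1C(C)=CC[C@@H](C(C)=C)[C@]1(C)CC(=C)C(=O)OC | intermediate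
7 | methyl (4aS,8aS)-4,4,7,8a-tetramethyl-8-oxo-1,2,3,4,4a,5,8,8a-octahydronaphthalene-2-carboxylate, C2 epimer mixture | O=C1C(C)=CC[C@H]2C(C)(C)CC(C(=O)OC)C[C@]12C | intermediate
8 | (4aS,8aS)-4,4,7,8a-tetramethyl-8-oxo-1,2,3,4,4a,5,8,8a-octahydronaphthalene-2-carboxylic acid, C2 epimer mixture | O=C1C(C)=CC[C@H]2C(C)(C)CC(C(=O)O)C[C@]12C | intermediate
9 | 2-thioxopyridin-1(2H)-yl ester of 8 (Barton ester) | O=C1C(C)=CC[C@H]2C(C)(C)CC(C(=O)ON3C=CC=CC3=S)C[C@]12C | intermediate (not isolated)
10 | (4aS,8aS)-2,5,5,8a-tetramethyl-4a,5,6,7,8,8a-hexahydronaphthalen-1(4H)-one | O=C1C(C)=CC[C@H]2C(C)(C)CCC[C@]12C | intermediate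
11 | lithium dienolate of 10 | [Li]OC1=C(C)C=C[C@H]2C(C)(C)CCC[C@]12C | intermediate (not isolated)
12 | (4aS,8aS)-2,5,5,8a-tetramethyl-4a,5,6,7,8,8a-hexahydronaphthalen-1-yl trifluoromethanesulfonate | O=S(=O)(OC1=C(C)C=C[C@H]2C(C)(C)CCC[C@]12C)C(F)(F)F | intermediate
13 | (R)-linalool | C=C[C@](C)(O)CCC=C(C)C | starting material
14 | (R)-triethyl[(3,7-dimethylocta-1,6-dien-3-yl)oxy]silane | C=C[C@](C)(O[Si](CC)(CC)CC)CCC=C(C)C | intermediate
15 | (R)-4-methyl-4-(triethylsilyloxy)hex-5-enal | C=C[C@](C)(O[Si](CC)(CC)CC)CCC=O | intermediate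
16 | (R)-4-methyl-4-(triethylsilyloxy)hex-5-enoic acid | C=C[C@](C)(O[Si](CC)(CC)CC)CCC(=O)O | intermediate
17 | 2-thioxopyridin-1(2H)-yl ester of 16 (Barton ester) | C=C[C@](C)(O[Si](CC)(CC)CC)CCC(=O)ON1C=CC=CC1=S | intermediate (not isolated)
18 | (R)-triethyl[(5-iodo-3-methylpent-1-en-3-yl)oxy]silane | C=C[C@](C)(O[Si](CC)(CC)CC)CCI | intermediate
19 | [(R)-3-methyl-3-(triethylsilyloxy)pent-4-en-1-yl]zinc iodide | C=C[C@](C)(O[Si](CC)(CC)CC)CC[Zn]I | intermediate (not isolated)
20 | triethyl{[(13R)-labda-6,8,14-trien-13-yl]oxy}silane | C=C[C@](C)(O[Si](CC)(CC)CC)CCC1=C(C)C=C[C@H]2C(C)(C)CCC[C@]12C | intermediate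
21 | triethyl{[(13R)-6α,9α-epidioxylabda-7,14-dien-13-yl]oxy}silane | C=C[C@](C)(O[Si](CC)(CC)CC)CC[C@@]13OO[C@@H](C=C1C)[C@H]2C(C)(C)CCC[C@@]23C | intermediate (not isolated)
22 | (13R)-9α-hydroxy-13-(triethylsilyloxy)labda-7,14-dien-6-one | C=C[C@](C)(O[Si](CC)(CC)CC)CC[C@@]1(O)C(C)=CC(=O)[C@H]2C(C)(C)CCC[C@]12C | intermediate
23 | (13R)-13-(triethylsilyloxy)labda-7,14-diene-6β,9α-diol | C=C[C@](C)(O[Si](CC)(CC)CC)CC[C@@]1(O)C(C)=C[C@@H](O)[C@H]2C(C)(C)CCC[C@]12C | intermediate
24 | (13R)-9α-hydroxy-13-(triethylsilyloxy)labda-7,14-dien-6β-yl acetate | C=C[C@](C)(O[Si](CC)(CC)CC)CC[C@@]1(O)C(C)=C[C@@H](OC(C)=O)[C@H]2C(C)(C)CCC[C@]12C | intermediate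
25 | (13R)-7-oxo-13-(triethylsilyloxy)labda-8,14-dien-6β-yl acetate | C=C[C@](C)(O[Si](CC)(CC)CC)CCC1=C(C)C(=O)[C@@H](OC(C)=O)[C@H]2C(C)(C)CCC[C@]12C | intermediate
26 | (13R)-13-hydroxy-7-oxolabda-8,14-dien-6β-yl acetate (CNP0328351.1) | C=C[C@](C)(O)CCC1=C(C)C(=O)[C@@H](OC(C)=O)[C@H]2C(C)(C)CCC[C@]12C | target

**Step count**

Total: 16 steps. Longest linear sequence: 12 steps (steps 1–6 and 11–16 from (R)-carvone); the linalool branch runs through steps 7–10 and joins at step 11.

**Steps most likely to fail**

1. Step 3 (radical ring closure). The hydride may transfer hydrogen to the acrylate or to the ring B enone instead of the isopropenyl group, or the tertiary radical may be reduced before it cyclizes, which would give plain hydrogenation. Fallback from 6: HBr (1 equiv) in AcOH/CH2Cl2 at 0 °C should add in the Markovnikov sense to the isopropenyl group and give the tertiary bromide F1. Slow addition of Bu3SnH with AIBN in refluxing benzene at high dilution then generates the same C4 radical by bromine abstraction, without any metal hydride acting on the alkenes. The radical closes 6-endo onto the acrylate and is reduced by the stannane, and the route is rejoined at 7.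

2. Step 11 (Negishi coupling). Oxidative addition and transmetallation at the triflate, which sits between the quaternary C10 and the methyl-bearing C8, may be slow, so that the alkylzinc is lost by β-hydride elimination or protonation and the triflate is hydrolysed. Fallback from 10 and 18, with no cross-coupling: iodine–lithium exchange on 18 (t-BuLi, Et2O/pentane, −78 °C) gives the alkyllithium F2. This adds to the C9 carbonyl of enone 10, expected from the α face, to give the tertiary allylic alcohol F3. Allylic oxidation of the ring CH2 at C6 (dirhodium tetrakis(caprolactamate) Rh2(cap)4, t-BuOOH) gives the 9β-hydroxy-7-en-6-one F4. Luche reduction as in step 13 gives the 6β,9β-diol F5, and acetylation as in step 14 gives the 6β-acetate F6. The chromium transposition of step 15 makes C9 trigonal, so either C9 epimer serves, and the route is rejoined at 25.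

3. Step 15 (oxidative transposition). The chromate shift between the congested C9 and C7 may be slow, and ionization of the tertiary allylic alcohol to dienes or loss of the silyl ether under the acidic chromium reagent may compete. Fallback from 24, separating transposition from oxidation: Ph3SiOReO3 (cat.) in Et2O at 0 °C should isomerize the tertiary allylic alcohol to the secondary 7-hydroxy-8-ene F7, driven by the tetrasubstituted alkene. Dess–Martin periodinane with NaHCO3 in CH2Cl2 then oxidizes C7, and the route is rejoined at 25.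

**Further compounds**

F1 | step 3 | methyl 2-{[(1S,6R)-6-(2-bromopropan-2-yl)-1,3-dimethyl-2-oxocyclohex-3-en-1-yl]methyl}prop-2-enoate | O=C1C(C)=CC[C@@H](C(C)(C)Br)[C@]1(C)CC(=C)C(=O)OC
F2 | step 11 | [(R)-3-methyl-3-(triethylsilyloxy)pent-4-en-1-yl]lithium | C=C[C@](C)(O[Si](CC)(CC)CC)CC[Li]
F3 | step 11 | (13R)-13-(triethylsilyloxy)labda-7,14-dien-9-ol with 9β-hydroxyl and 9α side chain | C=C[C@](C)(O[Si](CC)(CC)CC)CC[C@]1(O)C(C)=CC[C@H]2C(C)(C)CCC[C@]12C
F4 | step 11 | (13R)-9-hydroxy-13-(triethylsilyloxy)labda-7,14-dien-6-one with 9β-hydroxyl (C9 epimer of 22) | C=C[C@](C)(O[Si](CC)(CC)CC)CC[C@]1(O)C(C)=CC(=O)[C@H]2C(C)(C)CCC[C@]12C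
F5 | step 11 | (13R)-13-(triethylsilyloxy)labda-7,14-diene-6β,9-diol with 9β-hydroxyl (C9 epimer of 23) | C=C[C@](C)(O[Si](CC)(CC)CC)CC[C@]1(O)C(C)=C[C@@H](O)[C@H]2C(C)(C)CCC[C@]12C
F6 | step 11 | (13R)-9-hydroxy-13-(triethylsilyloxy)labda-7,14-dien-6β-yl acetate with 9β-hydroxyl (C9 epimer of 24) | C=C[C@](C)(O[Si](CC)(CC)CC)CC[C@]1(O)C(C)=C[C@@H](OC(C)=O)[C@H]2C(C)(C)CCC[C@]12C
F7 | step 15 | (13R)-7-hydroxy-13-(triethylsilyloxy)labda-8,14-dien-6β-yl acetate, C7 epimer mixture | C=C[C@](C)(O[Si](CC)(CC)CC)CCC1=C(C)C(O)[C@@H](OC(C)=O)[C@H]2C(C)(C)CCC[C@]12C
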